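**Retrosynthetic overview**

1. Numbering as in germacranolides: ring C1–C10 (oxirane C1/C10, C4=C5, lactone oxygen on C6, ring fusion C7, ester carbon C8, CH2 C9), lactone C11–C13, C14 on C10, C15 on C4. Target 31 ⇒ macrocyclic alcohol 23 by late operations only: C11 methylenation, O8 methacrylation, O14-directed epoxidation of C1=C10, O14 acetylation, O15 desilylation.
2. Key disconnection C9–C10 of the ten-membered ring: once the oxirane is taken back to the ring-trans C1=C10 alkene, the C8 carbinol is homoallylic to it (array O–C8–C9H2–C10(C14)=C1H). That array is the retron of a reductive alkyne–epoxide coupling, so 23 ⇒ alkynyl oxirane 22 (alkyne C1≡C10, oxirane C8–C9) carried on a preformed trans γ-lactone.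
3. 22 ⇒ chloromethyl ketone 20 (C8 by catalyst-controlled reduction, C9 from diazomethane) ⇒ acid 17 ⇒ Evans syn-aldol/lactonisation of succinyl imide 14 with enal 11 (sets C6 and C7).
4. 11 ⇒ Negishi coupling of the alkylzinc from iodide 5 (C1–C3, C10, C14) with (Z)-iodoalkenol 8 (C4–C6, C15), whose geometry fixes the ring-cis C4=C5 bond.
5. Ring order: γ-lactone (step 9), oxirane C8–C9 (step 13, consumed in step 14), ten-membered carbocycle (step 14), oxirane C1–C10 (step 19).

Key step: step 14

Remark: the SMILES is read as (1R,6R,7R,8S,10S) with C9 and C2 trans on the oxirane and C3 and C6 cis on C4=C5; TBS = tert-butyldimethylsilyl, PMB = 4-methoxybenzyl.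

**Route**

Step 1
Reactants: 1 prop-2-yn-1-ol
Product: 2 1-methoxy-4-[(prop-2-yn-1-yloxy)methyl]benzene
Conditions: NaH, PMBCl, Bu4NI (cat.), THF, 0 → 20 °C
Reagents that add atoms: 4-methoxybenzyl chloride, COc1ccc(CCl)cc1
Why: Williamson ether synthesis of a primary alkoxide with a benzylic chloride; the alkyl ether later protects O14 and can act as a donor to nickel in step 14.

Step 2
Reactants: 2 1-methoxy-4-[(prop-2-yn-1-yloxy)methyl]benzene; 3 oxirane
Product: 4 5-[(4-methoxybenzyl)oxy]pent-3-yn-1-ol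
Conditions: n-BuLi, THF, −78 °C; then 3, DMPU, −78 → 20 °C
Reagents that add atoms: none
Why: SN2 opening of oxirane by the lithium acetylide in a dipolar aprotic cosolvent adds C2 and C3 as a primary alcohol.

Step 3
Reactants: 4 5-[(4-methoxybenzyl)oxy]pent-3-yn-1-ol
Product: 5 1-{[(5-iodopent-2-yn-1-yl)oxy]methyl}-4-methoxybenzene
Conditions: I2, PPh3, imidazole, CH2Cl2, 0 °C
Reagents that add atoms: iodine, II
Why: Appel reaction of an unhindered primary alcohol, with displacement of the oxyphosphonium group by iodide.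

Step 4
Reactants: 6 but-2-yne-1,4-diol
Product: 7 4-[(tert-butyldimethylsilyl)oxy]but-2-yn-1-ol
Conditions: NaH (1 equiv), THF, 0 °C; then TBSCl
Reagents that add atoms: tert-butyldimethylsilyl chloride, C[Si](C)(Cl)C(C)(C)C
Why: monosilylation of a symmetrical diol through its monosodium alkoxide, which should stop cleanly at the mono-ether.

Step 5
Reactants: 7 4-[(tert-butyldimethylsilyl)oxy]but-2-yn-1-ol
Product: 8 (Z)-4-[(tert-butyldimethylsilyl)oxy]-3-iodobut-2-en-1-ol
Conditions: NaAlH2(OCH2CH2OMe)2 (Red-Al), THF, 0 °C; then I2, −78 → 0 °C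
Reagents that add atoms: iodine, II
Why: hydroxyl-directed trans-hydroalumination of the propargylic alcohol puts aluminium on the distal carbon (future C4), and iodinolysis with retention gives the (Z)-3-iodoalkenol, so the later C3 substituent is cis to C6.

Step 6
Reactants: 5 1-{[(5-iodopent-2-yn-1-yl)oxy]methyl}-4-methoxybenzene; 8 (Z)-4-[(tert-butyldimethylsilyl)oxy]-3-iodobut-2-en-1-ol
Product: 10 (E)-3-{[(tert-butyldimethylsilyl)oxy]methyl}-8-[(4-methoxybenzyl)oxy]oct-2-en-6-yn-1-ol (CH2OH cis to the C4 methylene), via alkylzinc iodide 9 (not isolated)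
Conditions: 5, Zn dust, LiCl, THF, 40 °C; then 8, Pd(OAc)2 (cat.), 2-dicyclohexylphosphino-2′,6′-dimethoxybiphenyl (SPhos), THF, 25 °C
Reagents that add atoms: none
Why: Negishi sp3–sp2 coupling with retention of the alkenyl iodide geometry; the alkylzinc reagent should tolerate the free hydroxyl, the internal alkyne and both ethers.

Step 7
Reactants: 10 (E)-3-{[(tert-butyldimethylsilyl)oxy]methyl}-8-[(4-methoxybenzyl)oxy]oct-2-en-6-yn-1-ol
Product: 11 (E)-3-{[(tert-butyldimethylsilyl)oxy]methyl}-8-[(4-methoxybenzyl)oxy]oct-2-en-6-ynal (CHO cis to the C4 methylene)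
Conditions: MnO2, CH2Cl2, 20 °C
Reagents that add atoms: none
Why: allylic oxidation with MnO2 under neutral conditions, which should leave the alkene geometry and the ethers untouched.

Step 8
Reactants: 12 (S)-4-benzyl-1,3-oxazolidin-2-one; 13 methyl 4-chloro-4-oxobutanoate
Product: 14 methyl 4-[(S)-4-benzyl-2-oxo-1,3-oxazolidin-3-yl]-4-oxobutanoate
Conditions: n-BuLi, THF, −78 °C; then 13, −78 → 0 °C
Reagents that add atoms: none
Why: N-acylation of the lithiated oxazolidinone by the acid chloride, the standard entry to Evans imides.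

Step 9
Reactants: 14 methyl 4-[(S)-4-benzyl-2-oxo-1,3-oxazolidin-3-yl]-4-oxobutanoate; 11 (E)-3-{[(tert-butyldimethylsilyl)oxy]methyl}-8-[(4-methoxybenzyl)oxy]oct-2-en-6-ynal
Product: 16 (S)-4-benzyl-3-{(2R,3S)-2-[(E)-2-(TBSOCH2)-7-(PMBO)hept-1-en-5-yn-1-yl]-5-oxooxolane-3-carbonyl}-1,3-oxazolidin-2-one (trans lactone), via aldol adduct 15 (not isolated)
Conditions: Bu2BOTf, i-Pr2NEt, CH2Cl2, −78 °C; 11, −78 → 0 °C; pH 7 buffer, MeOH, H2O2; then PPTS (cat.), PhMe, 50 °C
Reagents that add atoms: none
Why: Evans syn-aldol reaction in which the (Z)-boron enolate of the imide (future C7) adds to the enal through a chair transition state, the (S)-benzyl auxiliary setting C6 and C7 with the syn relationship, after which the C6 hydroxyl lactonises onto the methyl ester to give the trans-disubstituted γ-lactone.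

Step 10
Reactants: 16 lactone imide
Product: 17 (2R,3S)-2-[(E)-2-(TBSOCH2)-7-(PMBO)hept-1-en-5-yn-1-yl]-5-oxooxolane-3-carboxylic acid
Conditions: LiOH, H2O2, THF/H2O, 0 °C; Na2SO3; then HCl (1 M) to pH 3
Reagents that add atoms: hydrogen peroxide (as LiOOH), OO
Why: hydroperoxide cleaves the exocyclic imide carbonyl selectively, and any opened lactone should re-close on acidification because the γ-lactone is the only five-membered option.

Step 11
Reactants: 17 lactone acid
Product: 20 (4S,5R)-4-(chloroacetyl)-5-[(E)-2-(TBSOCH2)-7-(PMBO)hept-1-en-5-yn-1-yl]oxolan-2-one, via mixed anhydride 18 (not isolated), via diazoketone 19 (not isolated)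
Conditions: i-BuOCOCl, N-methylmorpholine, THF, −20 °C; CH2N2, Et2O, 0 °C; then HCl (1 M in Et2O, 1.05 equiv), −20 °C
Reagents that add atoms: diazomethane, C=[N+]=[N-]; hydrogen chloride, Cl
Why: acylation of diazomethane by the mixed anhydride (first stage of an Arndt–Eistert sequence) followed by protonation and chloride displacement of N2 gives the chloromethyl ketone, the stoichiometric HCl being consumed by the diazo group so that the silyl ether should survive.

Step 12
Reactants: 20 chloromethyl ketone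
Product: 21 (4R,5R)-4-[(R)-2-chloro-1-hydroxyethyl]-5-[(E)-2-(TBSOCH2)-7-(PMBO)hept-1-en-5-yn-1-yl]oxolan-2-one
Conditions: (R)-1-methyl-3,3-diphenyltetrahydro-1H,3H-pyrrolo[1,2-c][1,3,2]oxazaborole [(R)-Me-CBS, 20 mol%], catecholborane, PhMe, −78 °C
Reagents that add atoms: none
Why: Corey–Bakshi–Shibata reduction in which the (R)-catalyst, treating the branched lactone carbon as the large group and CH2Cl as the small one, delivers hydride to the face that gives the (R)-chlorohydrin (O8 syn to C11 along the C6–C9 chain), while catecholborane at −78 °C should not touch alkyne or lactone.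

Step 13
Reactants: 21 chlorohydrin
Product: 22 (4S,5R)-4-[(R)-oxiran-2-yl]-5-[(E)-2-(TBSOCH2)-7-(PMBO)hept-1-en-5-yn-1-yl]oxolan-2-one
Conditions: t-BuOK (1.05 equiv), THF, −20 °C
Reagents that add atoms: none
Why: intramolecular Williamson closure (3-exo-tet) of the chlorohydrin alkoxide, which breaks only the C9–Cl bond and so keeps the C8 configuration.

Step 14
Reactants: 22 alkynyl oxirane lactone
Product: 23 (6R,7R,8S)-8-hydroxy-14-(PMBO)-15-(TBSO)-13-norgermacra-1(10),4-dien-12,6-olide (ring-trans C1=C10, ring-cis C4=C5, trans-fused γ-lactone with C11H2)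
Conditions: Ni(cod)2 (30 mol%), PBu3 (60 mol%), Et3B (3 equiv), degassed THF, 40 °C, slow addition of 22 to 0.003 M; then NaHCO3 (aq)
Reagents that add atoms: none
Why: Proposed new method: zerovalent nickel, with Et3B as Lewis acid, should add oxidatively to the unsubstituted C9–O bond of the oxirane, and the alkyne should insert syn into the Ni–C9 bond (C9 to C10, nickel to C1) to give a six-membered oxanickelacycle; ethyl transfer from Et3B, β-hydride elimination and C1–H reductive elimination then release the O8 borinate, which is hydrolysed on work-up. The closest known reaction type is the nickel-catalysed reductive coupling of alkynes with terminal epoxides to homoallylic alcohols (known intermolecularly and for five- and six-membered rings), together with the nickel-catalysed reductive macrocyclisation of alkynals. The ten-membered carbocycle is closed in the endo mode with respect to both partners: both alkyne carbons and both oxirane carbons become ring atoms, with attack at the CH2 terminus C9. No stereocentre is created: C8 keeps the oxirane configuration because its C–O bond is never broken, and the syn delivery of C9 and H across the alkyne fixes C9 trans to C2 on C1=C10. The step needs regioselectivity at the alkyne (C–C bond at C10, not C1), which the substrate supports through the C14 ether oxygen, able to chelate nickel in a five-membered ring only when nickel sits on C1, and through the alternative being a nine-membered ring with an exocyclic alkene. It also needs ring closure to outrun oligomerisation, which the trans-lactone, the ring-cis C4=C5 bond and high dilution should favour.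

Step 15
Reactants: 23 macrocyclic hydroxy lactone
Product: 24 (6R,7R,8S,11R)-13-(dimethylamino)-8-hydroxy-14-(PMBO)-15-(TBSO)germacra-1(10),4-dien-12,6-olide (CH2NMe2 on C11 trans to C8)
Conditions: LiN(i-Pr)2 (2.5 equiv), THF, −78 °C; then CH2=NMe2+ I−, −78 → 0 °C
Reagents that add atoms: dimethylmethyleneammonium iodide, C=[N+](C)C.[I-]
Why: Mannich alkylation of the lactone enolate (formed as the O8-alkoxide/C11-enolate dianion, the enolate being inert to the alkoxide) with the iminium salt, which should enter anti to the C7–C8 bond, the new C11 centre being removed again in step 16.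

Step 16
Reactants: 24 Mannich base
Product: 26 (6R,7R,8S)-8-hydroxy-14-(PMBO)-15-(TBSO)germacra-1(10),4,11(13)-trien-12,6-olide, via trimethylammonium iodide 25 (not isolated)
Conditions: MeI, MeOH, 20 °C; then NaHCO3 (aq), CH2Cl2, 20 °C
Reagents that add atoms: none
Why: N-quaternisation followed by E1cB (Hofmann-type) elimination of trimethylamine from the β-ammonio lactone gives the exocyclic C11=C13 alkene under conditions mild enough for the diene and the free hydroxyl.

Step 17
Reactants: 26 α-methylene lactone alcohol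
Product: 27 8-O-methacrylate of 26
Conditions: methacrylic anhydride, Et3N, DMAP (cat.), CH2Cl2, 0 → 20 °C
Reagents that add atoms: methacrylic anhydride, C=C(C)C(=O)OC(=O)C(C)=C
Why: DMAP-catalysed acylation of the only free hydroxyl (O8), with retention at C8.

Step 18
Reactants: 27 methacrylate
Product: 28 14-hydroxy compound (27 without the PMB group)
Conditions: DDQ, CH2Cl2/pH 7 buffer, 0 °C
Reagents that add atoms: none
Why: oxidative cleavage of the electron-rich PMB ether through its benzylic oxocarbenium ion, to which silyl ether, esters and the electron-poor alkenes are inert.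

Step 19
Reactants: 28 allylic alcohol
Product: 29 (1R,6R,7R,8S,10S)-1,10-epoxy-14-hydroxy-8-(methacryloyloxy)-15-(TBSO)germacra-4,11(13)-dien-12,6-olide
Conditions: VO(acac)2 (cat.), t-BuOOH, CH2Cl2, 0 °C
Reagents that add atoms: tert-butyl hydroperoxide, CC(C)(C)OO
Why: hydroxyl-directed epoxidation in which the vanadium alkoxide of O14 delivers the peroxide oxygen only to the neighbouring C1=C10 bond and to its exposed outer face, the face that peripheral epoxidation of germacra-1(10)-enolides normally takes and that gives the trans-oxirane (1R,10S), while the acrylate alkenes and the undirected C4=C5 bond should not react.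

Step 20
Reactants: 29 epoxy alcohol
Product: 30 14-O-acetate of 29
Conditions: Ac2O, pyridine, DMAP (cat.), CH2Cl2, 0 °C
Reagents that add atoms: acetic anhydride, CC(=O)OC(C)=O
Why: acetylation of the primary hydroxyl under basic, non-nucleophilic conditions that should leave the oxirane closed.

Step 21
Reactants: 30 silyl ether
Product: 31 (1R,6R,7R,8S,10S)-14-acetoxy-1,10-epoxy-15-hydroxy-8-(methacryloyloxy)germacra-4,11(13)-dien-12,6-olide (ring-cis C4=C5), the target
Conditions: Bu4NF, AcOH (1:1), THF, 0 → 20 °C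
Reagents that add atoms: none
Why: fluoride-induced cleavage of the primary silyl ether, buffered with acetic acid so that the oxirane, both esters and the α-methylene lactone should survive.

**Compound list**

1 | prop-2-yn-1-ol | C#CCO | starting material
2 | 1-methoxy-4-[(prop-2-yn-1-yloxy)methyl]benzene | C#CCOCc1ccc(OC)cc1 | intermediate
3 | oxirane | C1CO1 | starting material
4 | 5-[(4-methoxybenzyl)oxy]pent-3-yn-1-ol | OCCC#CCOCc1ccc(OC)cc1 | intermediate
5 | 1-{[(5-iodopent-2-yn-1-yl)oxy]methyl}-4-methoxybenzene | ICCC#CCOCc1ccc(OC)cc1 | intermediate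
6 | but-2-yne-1,4-diol | OCC#CCO | starting material
7 | 4-[(tert-butyldimethylsilyl)oxy]but-2-yn-1-ol | OCC#CCO[Si](C)(C)C(C)(C)C | intermediate
8 | (Z)-4-[(tert-butyldimethylsilyl)oxy]-3-iodobut-2-en-1-ol | OC/C=C(\I)CO[Si](C)(C)C(C)(C)C | intermediate
9 | {5-[(4-methoxybenzyl)oxy]pent-3-yn-1-yl}zinc iodide | I[Zn]CCC#CCOCc1ccc(OC)cc1 | intermediate
10 | (E)-3-{[(tert-butyldimethylsilyl)oxy]methyl}-8-[(4-methoxybenzyl)oxy]oct-2-en-6-yn-1-ol | OC/C=C(\CCC#CCOCc1ccc(OC)cc1)CO[Si](C)(C)C(C)(C)C | intermediate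
11 | (E)-3-{[(tert-butyldimethylsilyl)oxy]methyl}-8-[(4-methoxybenzyl)oxy]oct-2-en-6-ynal | O=C/C=C(\CCC#CCOCc1ccc(OC)cc1)CO[Si](C)(C)C(C)(C)C | intermediate
12 | (S)-4-benzyl-1,3-oxazolidin-2-one | O=C1N[C@@H](Cc2ccccc2)CO1 | starting material
13 | methyl 4-chloro-4-oxobutanoate | COC(=O)CCC(Cl)=O | starting material
14 | methyl 4-[(S)-4-benzyl-2-oxo-1,3-oxazolidin-3-yl]-4-oxobutanoate | COC(=O)CCC(=O)N1[C@@H](Cc2ccccc2)COC1=O | intermediate
15 | methyl (3S,4R,5E)-3-{[(S)-4-benzyl-2-oxo-1,3-oxazolidin-3-yl]carbonyl}-4-hydroxy-6-(TBSOCH2)-11-(PMBO)undec-5-en-9-ynoate (syn aldol adduct) | O=C1OC[C@H](Cc2ccccc2)N1C(=O)[C@@H](CC(=O)OC)[C@H](O)/C=C(\CCC#CCOCc1ccc(OC)cc1)CO[Si](C)(C)C(C)(C)C | intermediate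
16 | (S)-4-benzyl-3-{(2R,3S)-2-[(E)-2-(TBSOCH2)-7-(PMBO)hept-1-en-5-yn-1-yl]-5-oxooxolane-3-carbonyl}-1,3-oxazolidin-2-one | O=C1C[C@H](C(=O)N2[C@@H](Cc3ccccc3)COC2=O)[C@@H](/C=C(\CCC#CCOCc2ccc(OC)cc2)CO[Si](C)(C)C(C)(C)C)O1 | intermediate
17 | (2R,3S)-2-[(E)-2-(TBSOCH2)-7-(PMBO)hept-1-en-5-yn-1-yl]-5-oxooxolane-3-carboxylic acid | O=C1C[C@H](C(=O)O)[C@@H](/C=C(\CCC#CCOCc2ccc(OC)cc2)CO[Si](C)(C)C(C)(C)C)O1 | intermediate
18 | mixed anhydride of 17 with isobutyl hydrogen carbonate | O=C1C[C@H](C(=O)OC(=O)OCC(C)C)[C@@H](/C=C(\CCC#CCOCc2ccc(OC)cc2)CO[Si](C)(C)C(C)(C)C)O1 | intermediate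
19 | (4S,5R)-4-(diazoacetyl)-5-[(E)-2-(TBSOCH2)-7-(PMBO)hept-1-en-5-yn-1-yl]oxolan-2-one | O=C1C[C@H](C(=O)C=[N+]=[N-])[C@@H](/C=C(\CCC#CCOCc2ccc(OC)cc2)CO[Si](C)(C)C(C)(C)C)O1 | intermediate
20 | (4S,5R)-4-(chloroacetyl)-5-[(E)-2-(TBSOCH2)-7-(PMBO)hept-1-en-5-yn-1-yl]oxolan-2-one | O=C1C[C@H](C(=O)CCl)[C@@H](/C=C(\CCC#CCOCc2ccc(OC)cc2)CO[Si](C)(C)C(C)(C)C)O1 | intermediate
21 | (4R,5R)-4-[(R)-2-chloro-1-hydroxyethyl]-5-[(E)-2-(TBSOCH2)-7-(PMBO)hept-1-en-5-yn-1-yl]oxolan-2-one | O=C1C[C@H]([C@@H](O)CCl)[C@@H](/C=C(\CCC#CCOCc2ccc(OC)cc2)CO[Si](C)(C)C(C)(C)C)O1 | intermediate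
22 | (4S,5R)-4-[(R)-oxiran-2-yl]-5-[(E)-2-(TBSOCH2)-7-(PMBO)hept-1-en-5-yn-1-yl]oxolan-2-one | O=C1C[C@H]([C@@H]2CO2)[C@@H](/C=C(\CCC#CCOCc2ccc(OC)cc2)CO[Si](C)(C)C(C)(C)C)O1 | intermediate
23 | (6R,7R,8S)-8-hydroxy-14-(PMBO)-15-(TBSO)-13-norgermacra-1(10),4-dien-12,6-olide (ring-trans C1=C10, ring-cis C4=C5, C11H2) | O[C@H]1C/C(COCc3ccc(OC)cc3)=C/CC/C(CO[Si](C)(C)C(C)(C)C)=C\[C@H]2OC(=O)C[C@H]12 | intermediate
24 | (6R,7R,8S,11R)-13-(dimethylamino)-8-hydroxy-14-(PMBO)-15-(TBSO)germacra-1(10),4-dien-12,6-olide | O[C@H]1C/C(COCc3ccc(OC)cc3)=C/CC/C(CO[Si](C)(C)C(C)(C)C)=C\[C@H]2OC(=O)[C@@H](CN(C)C)[C@H]12 | intermediate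
25 | N-methyl quaternary ammonium iodide of 24 | O[C@H]1C/C(COCc3ccc(OC)cc3)=C/CC/C(CO[Si](C)(C)C(C)(C)C)=C\[C@H]2OC(=O)[C@@H](C[N+](C)(C)C)[C@H]12.[I-] | intermediate
26 | (6R,7R,8S)-8-hydroxy-14-(PMBO)-15-(TBSO)germacra-1(10),4,11(13)-trien-12,6-olide | O[C@H]1C/C(COCc3ccc(OC)cc3)=C/CC/C(CO[Si](C)(C)C(C)(C)C)=C\[C@H]2OC(=O)C(=C)[C@H]12 | intermediate
27 | (6R,7R,8S)-8-(methacryloyloxy)-14-(PMBO)-15-(TBSO)germacra-1(10),4,11(13)-trien-12,6-olide | C=C(C)C(=O)O[C@H]1C/C(COCc3ccc(OC)cc3)=C/CC/C(CO[Si](C)(C)C(C)(C)C)=C\[C@H]2OC(=O)C(=C)[C@H]12 | intermediate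
28 | (6R,7R,8S)-14-hydroxy-8-(methacryloyloxy)-15-(TBSO)germacra-1(10),4,11(13)-trien-12,6-olide | C=C(C)C(=O)O[C@H]1C/C(CO)=C/CC/C(CO[Si](C)(C)C(C)(C)C)=C\[C@H]2OC(=O)C(=C)[C@H]12 | intermediate
29 | (1R,6R,7R,8S,10S)-1,10-epoxy-14-hydroxy-8-(methacryloyloxy)-15-(TBSO)germacra-4,11(13)-dien-12,6-olide | C=C(C)C(=O)O[C@H]1C[C@@]2(CO)O[C@@H]2CC/C(CO[Si](C)(C)C(C)(C)C)=C\[C@H]2OC(=O)C(=C)[C@H]12 | intermediate
30 | (1R,6R,7R,8S,10S)-14-acetoxy-1,10-epoxy-8-(methacryloyloxy)-15-(TBSO)germacra-4,11(13)-dien-12,6-olide | C=C(C)C(=O)O[C@H]1C[C@@]2(COC(C)=O)O[C@@H]2CC/C(CO[Si](C)(C)C(C)(C)C)=C\[C@H]2OC(=O)C(=C)[C@H]12 | intermediate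
31 | (1R,6R,7R,8S,10S)-14-acetoxy-1,10-epoxy-15-hydroxy-8-(methacryloyloxy)germacra-4,11(13)-dien-12,6-olide (CNP0306006.2) | C=C(C)C(=O)O[C@H]1C[C@@]2(COC(C)=O)O[C@@H]2CC/C(CO)=C\[C@H]2OC(=O)C(=C)[C@H]12 | target

**Step count and risks**

Total steps: 21. Longest linear sequence: 18 steps (1–3, 6, 7, 9–21).

Steps most likely to fail:

1. Step 14 (proposed new method). The C–C bond may form at C1 instead of C10 (nine-membered ring with exocyclic alkene), intermolecular coupling may lead to oligomers, or the dialkyl alkyne may insert too slowly. The fallback sets out from 22 and returns at 23, fixing the regiochemistry before ring closure. Syn-hydrostannation with Bu3SnH and PdCl2(PPh3)2 (THF, 0 °C), tin going to C10 next to the ether-bearing carbon, would give the alkenylstannane F1. Iododestannylation with I2 (CH2Cl2, 0 °C) would give, with retention, the alkenyl iodide F2 (iodine on C10, trans to C2). The ring would then be closed by the nickel-catalysed cross-electrophile coupling of alkenyl halides with terminal epoxides, a coupling established intermolecularly (NiCl2(dme), 4,4′-di-tert-butyl-2,2′-bipyridine, NaI, Et3N·HCl, Mn powder, DMPU, high dilution). In it the iodohydrin formed in situ is joined at C9 with retention of the alkene geometry.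

2. Step 15. The O8 alkoxide may attack the lactone carbonyl before enolisation is complete (translactonisation to the 8,12-lactone), or the second deprotonation may be incomplete. The fallback sets out from 23 and returns at 26, removing the alkoxide altogether. Silylation (Et3SiOTf, 2,6-lutidine, CH2Cl2, −78 °C) would give the triethylsilyl ether F3. The same Mannich alkylation on the mono-enolate (LiN(i-Pr)2, then CH2=NMe2+ I−) would give the amine F4. MeI followed by NaHCO3 would give the α-methylene lactone silyl ether F5. PPTS in MeOH at 0 °C should then remove the secondary triethylsilyl group selectively in the presence of the primary TBS ether.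

3. Step 19. Oxygen may be delivered to the other face of C1=C10 if a different ring conformer reacts, or the Lewis-acidic catalyst may trigger transannular opening of the epoxy alcohol. The fallback sets out from 28 and returns at 29, replacing substrate control by reagent control: Sharpless asymmetric epoxidation (Ti(OiPr)4, L-(+)-diethyl tartrate, t-BuOOH, 4 Å molecular sieves, CH2Cl2, −20 °C). For this 2,3-disubstituted allylic alcohol the L-(+)-tartrate is the enantiomer that delivers oxygen to the face giving (1R,10S). No new compound is formed (F0).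

**Further compounds**

F1 | step 14 | alkenylstannane: 22 with the alkyne hydrostannylated, Bu3Sn on C10 and trans to C2 (E) | O=C1C[C@H]([C@@H]2CO2)[C@@H](/C=C(\CC/C=C(/[Sn](CCCC)(CCCC)CCCC)COCc3ccc(OC)cc3)CO[Si](C)(C)C(C)(C)C)O1
F2 | step 14 | alkenyl iodide: 22 with the alkyne replaced by CH=C(I), iodine on C10 and trans to C2 (E) | O=C1C[C@H]([C@@H]2CO2)[C@@H](/C=C(\CC/C=C(/I)COCc3ccc(OC)cc3)CO[Si](C)(C)C(C)(C)C)O1
F3 | step 15 | 8-O-triethylsilyl ether of 23 | CC[Si](CC)(CC)O[C@H]1C/C(COCc3ccc(OC)cc3)=C/CC/C(CO[Si](C)(C)C(C)(C)C)=C\[C@H]2OC(=O)C[C@H]12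
F4 | step 15 | 8-O-triethylsilyl ether of 24 | CC[Si](CC)(CC)O[C@H]1C/C(COCc3ccc(OC)cc3)=C/CC/C(CO[Si](C)(C)C(C)(C)C)=C\[C@H]2OC(=O)[C@@H](CN(C)C)[C@H]12
F5 | step 15 | 8-O-triethylsilyl ether of 26 | CC[Si](CC)(CC)O[C@H]1C/C(COCc3ccc(OC)cc3)=C/CC/C(CO[Si](C)(C)C(C)(C)C)=C\[C@H]2OC(=O)C(=C)[C@H]12
F0 | step 19 | none | none
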